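**Plan** (core numbering: C1 ketone, C2=C3(CH3), C4, C5, C6 (CH3, CH2O), C7 (OAc), C8, C9 (O-senecioyl), C10 (CH3), C11; cyclobutane = C4–C5–C11–C10)
- Retrosynthesis: the three acyl groups come off last; then the cyclobutane bond C10–C11 is cut and C10 is returned to C1. The triad C1(=O)–C11(H)–C10 of the bicyclo[3.1.1]hept-3-en-2-one is the retron of a semipinacol 1,2-shift: C1 was a bridgehead carbinol, C11 carried a leaving group, C10 was the one-carbon bridge and C2=C3 the double bond of a norbornene.
- That norbornene, with its seven-membered ring, is cut at C4–C5 and C1–C11 (intramolecular Diels–Alder) into a 5,5-disubstituted 1-silyloxycyclopentadiene tethered to an (E)-alkenylboronate; the chain is cut at C9–C10 (aldol, then C10 methylation) and at C6–C7 (alcohol/isoprene monoxide coupling).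
- Forward order of rings: temporary 1,3-dioxane; purchased cyclopentenone; norbornene and seven-membered ring together; cyclobutane and cyclohexenone together in the rearrangement.
- Stereochemistry: C6/C7 from one catalyst-controlled C–C coupling; C9 by 1,3-anti induction from C7; C10 by chelate-controlled methylation from C9; C4, C5, C1, C11 from C10 and the (E)-alkene in the cycloaddition; C11 is inverted in the shift.

Key step: step 16

Remark: 1, 2 and 9 are taken as purchased; step 1 is assumed to follow its chair model (secondary OH anti to CH2OH), and the ligand enantiomer is the one that gives the 3R carbinol.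

Step 1
Reactants: 1 3-[(4-methoxybenzyl)oxy]propan-1-ol; 2 2-methyl-2-vinyloxirane
Product: 3 (2R,3R)-2-ethenyl-5-[(4-methoxybenzyl)oxy]-2-methylpentane-1,3-diol
Conditions: [Ir(cod)Cl]2 (2.5 mol%), Tol-BINAP (5 mol%), 4-cyano-3-nitrobenzoic acid, allyl acetate, K3PO4 (5 mol%), THF, 60 °C
Reagents that add atoms: none
Why: Iridium-catalysed redox-triggered tert-(hydroxy)prenylation of a primary alcohol (Krische-type carbonyl allylation), in which the aldehyde formed from 1 should add to the (E)-σ-allyliridium from 2 through a chair transition state with CH2OH pseudo-equatorial, so that the new C7 hydroxyl is anti to CH2OH and C6 and C7 are set together under catalyst control.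

Step 2
Reactants: 3 diol
Product: 4 primary TBS ether of 3
Conditions: TBSCl, imidazole, CH2Cl2, 0 °C
Reagents that add atoms: tert-butyldimethylsilyl chloride, CC(C)(C)[Si](C)(C)Cl
Why: Selective silylation of the primary over the hindered secondary hydroxyl marks this CH2O arm as the future dienophile carbon.

Step 3
Reactants: 4 primary TBS ether
Product: 5 diol with CH2OH in place of vinyl
Conditions: O3, CH2Cl2/MeOH, −78 °C; NaBH4, −78 → −20 °C
Reagents that add atoms: ozone, [O-][O+]=O
Why: Ozonolysis with reductive work-up should turn the isolated vinyl group into the second CH2OH arm (the future angelate carbon) without touching the quaternary centre, the low reduction temperature guarding against silyl migration between the two arms.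

Step 4
Reactants: 5 diol
Product: 6 acetonide (1,3-dioxane, C4 side chain cis to C5 methyl)
Conditions: 2,2-dimethoxypropane, PPTS (cat.), CH2Cl2, rt
Reagents that add atoms: 2,2-dimethoxypropane, COC(C)(C)OC
Why: Acetal formation on the only 1,3-diol protects C7–O and the new CH2–O together and pre-folds the later tether (side chain and silyloxymethyl arm trans, both equatorial).

Step 5
Reactants: 6 acetonide
Product: 7 primary alcohol
Conditions: DDQ, CH2Cl2/pH 7 buffer, 0 °C
Reagents that add atoms: none
Why: Oxidative cleavage of the PMB ether with DDQ is orthogonal to the acetonide and the silyl ether.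

Step 6
Reactants: 7 primary alcohol
Product: 8 2-[(4R,5R)-5-{[(tert-butyldimethylsilyl)oxy]methyl}-2,2,5-trimethyl-1,3-dioxan-4-yl]acetaldehyde
Conditions: Dess–Martin periodinane, NaHCO3, CH2Cl2, 0 °C → rt
Reagents that add atoms: none
Why: Dess–Martin oxidation should give the β-alkoxy aldehyde under buffered conditions that avoid β-elimination.

Step 7
Reactants: 8 aldehyde; 9 3-methylcyclopent-2-en-1-one
Product: 11 aldol adduct (9R carbinol, mixture at the ring carbon), via trimethylsilyl dienol ether 10 (not isolated)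
Conditions: 9, LDA, THF, −78 °C, then TMSCl; crude 10 + 8, BF3·OEt2, CH2Cl2, −78 °C
Reagents that add atoms: chlorotrimethylsilane, C[Si](C)(C)Cl (its silicon is carried only by intermediate 10 and is lost again on work-up)
Why: Kinetic α'-enolisation and silylation of 9 gives a 2-silyloxydiene whose BF3-promoted Mukaiyama aldol addition to the β-alkoxy aldehyde should follow the polar 1,3-anti model and so fix C9 relative to C7, the neighbouring ring carbon being left as a mixture because step 8 re-forms it.

Step 8
Reactants: 11 aldol adduct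
Product: 12 (5S)-5-[(1R)-1-hydroxy-2-(dioxanyl)ethyl]-3,5-dimethylcyclopent-2-en-1-one
Conditions: LDA (2.3 equiv), THF, −78 → −40 °C; MeI, DMPU, −78 → −30 °C
Reagents that add atoms: iodomethane, CI
Why: Frater–Seebach-type dianion alkylation, in which the chelated lithium alkoxide/α'-enolate should be methylated on the face anti to the C8 chain of the carbinol, so that the C9 configuration dictates the quaternary C10 and both epimers of 11 converge.

Step 9
Reactants: 12 methylated aldol
Product: 13 C9 TBS ether of 12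
Conditions: TBSOTf, 2,6-lutidine, CH2Cl2, −78 → 0 °C
Reagents that add atoms: tert-butyldimethylsilyl triflate, CC(C)(C)[Si](C)(C)OS(=O)(=O)C(F)(F)F
Why: Silylation with the triflate protects the hindered C9 hydroxyl as a bulky, non-participating ether before a leaving group is placed at C11.

Step 10
Reactants: 13 bis-silyl ether
Product: 14 primary alcohol (C9–OTBS kept)
Conditions: HF·pyridine, pyridine, THF, 0 °C
Reagents that add atoms: none
Why: Buffered HF·pyridine should cleave the primary TBS ether much faster than the hindered secondary one (chemoselective desilylation).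

Step 11
Reactants: 14 primary alcohol
Product: 15 neopentyl aldehyde
Conditions: Dess–Martin periodinane, NaHCO3, CH2Cl2, rt
Reagents that add atoms: none
Why: Dess–Martin oxidation gives a non-enolisable aldehyde and leaves the enone and acetal alone.

Step 12
Reactants: 15 aldehyde
Product: 16 (E)-alkenyl pinacol boronate
Conditions: Cl2CHB(pin), CrCl2, LiI, THF, rt
Reagents that add atoms: 2-(dichloromethyl)-4,4,5,5-tetramethyl-1,3,2-dioxaborolane, ClC(Cl)B1OC(C)(C)C(C)(C)O1
Why: Takai–Utimoto boryl-olefination should give the (E)-alkenylboronate selectively and is chemoselective for the aldehyde over the enone.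

Step 13
Reactants: 16 alkenylboronate
Product: 18 Diels–Alder adduct (norbornene: bridgehead C1–OSiMe3, endo C11–B(pin), C6 exo on C5), via trimethylsilyl dienol ether 17 (not isolated)
Conditions: TMSOTf, Et3N, CH2Cl2, 0 °C; then toluene, BHT, 110 °C
Reagents that add atoms: trimethylsilyl triflate, C[Si](C)(C)OS(=O)(=O)C(F)(F)F
Why: Soft γ-enolisation at ring C4–H gives a 1-silyloxy-3-methylcyclopentadiene whose quaternary C10 blocks hydrogen shifts, and the intramolecular Diels–Alder reaction should join C4 (largest HOMO coefficient) to C5 and C1 to C11, the tether forcing C6 exo and the (E)-alkene therefore placing boron endo, so that C10 dictates C1, C4, C5 and C11 while the seven-membered ring forms.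

Step 14
Reactants: 18 adduct
Product: 19 diol (bridgehead C1–OH, endo C11–OH)
Conditions: H2O2, NaOH, THF/H2O, 0 °C; then K2CO3, MeOH, rt
Reagents that add atoms: hydrogen peroxide, OO
Why: Boronate oxidation proceeds with retention and should give the endo C11 alcohol, and methanolysis frees the bridgehead hydroxyl.

Step 15
Reactants: 19 diol
Product: 20 endo C11 mesylate (C1–OH free)
Conditions: MsCl (1.1 equiv), Et3N, CH2Cl2, −20 °C
Reagents that add atoms: methanesulfonyl chloride, CS(Cl)(=O)=O
Why: Selective sulfonylation of the secondary alcohol beside an unreactive tertiary bridgehead hydroxyl.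

Step 16
Reactants: 20 hydroxy mesylate
Product: 22 tricyclic enone (C9–OTBS, C6/C7 acetonide), via diethylaluminium alkoxide 21 (not isolated)
Conditions: Et3Al (3 equiv), CH2Cl2, −78 → 0 °C
Reagents that add atoms: none
Why: Proposed new method: Et3Al converts the bridgehead C1–OH into its aluminium alkoxide 21 (ethane is lost) and a second aluminium centre activates the mesylate, so the C1–C10 bond, antiperiplanar to the endo C11–OMs bond, shifts to C11 while C1 becomes the carbonyl, already conjugated with C2=C3 (semipinacol 1,2-shift). The closest known reaction type is the organoaluminium-promoted semipinacol rearrangement of 2-mesyloxy alcohols (Suzuki–Tsuchihashi), its bridged-ring versions (bicyclo[2.2.2]octane to bicyclo[3.2.1]octane) and the bornyl/pinyl Wagner–Meerwein pair; what is new is the strain-raising direction from a norbornene to a bicyclo[3.1.1]heptenone, which the formation of C=O and the enone plus loss of mesylate should outweigh. Ring closure: the five-membered ring C1–C11–C5–C4–C10 contracts to the cyclobutane C4–C5–C11–C10 by a suprafacial 1,2-alkyl shift with backside displacement at C11, and the cyclopentene C1–C2–C3–C4–C10 grows into the cyclohexenone by taking up C11. The one new stereocentre, C11, is made with inversion and so is dictated by the endo mesylate (from the (E)-alkenylboronate and stereoretentive oxidation); C10 migrates with retention and C4, C5, C6, C7 and C9 are untouched. The selectivity needed is migration of C10 and not of vinylic C2, and no capture of C11 by oxygen: only C1–C10 is antiperiplanar to the endo leaving group (C1–C2 is gauche), and the C9 oxygen, which lies over the exo face of C11, is held as a bulky TBS ether that an aluminium alkoxide cannot transfer or unmask. Low temperature and the covalent Al–O bond should also hold back cycloreversion of the 1-oxidonorbornene.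

Step 17
Reactants: 22 silyl ether enone
Product: 23 C9 alcohol
Conditions: TBAF, THF, 45 °C
Reagents that add atoms: none
Why: Fluoride cleavage of the hindered secondary silyl ether; acetonide and enone should be inert.

Step 18
Reactants: 23 C9 alcohol
Product: 24 C9 3-methylbut-2-enoate
Conditions: 3-methylbut-2-enoic acid, EDC·HCl, DMAP, CH2Cl2, 0 °C → rt
Reagents that add atoms: 3-methylbut-2-enoic acid, CC(C)=CC(=O)O
Why: Steglich esterification with the conjugated acid avoids the ketene pathway that deconjugates the corresponding acid chloride.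

Step 19
Reactants: 24 senecioate acetonide
Product: 25 diol (C7–OH, C6–CH2OH)
Conditions: AcOH/H2O/THF (3:1:1), 45 °C
Reagents that add atoms: none
Why: Mild acidic acetal hydrolysis releases both hydroxyls; the ester, enone and cyclobutane should tolerate dilute acetic acid.

Step 20
Reactants: 25 diol
Product: 26 primary angelate (C7–OH free)
Conditions: angelic acid, 2,4,6-trichlorobenzoyl chloride, Et3N, toluene, rt; then 25, 80 °C
Reagents that add atoms: angelic acid, C/C=C(/C)C(=O)O
Why: Yamaguchi-type mixed-anhydride acylation without nucleophilic catalyst should install the (Z)-2-methylbut-2-enoate without Z to E isomerisation, the primary neopentyl alcohol reacting before the hindered secondary one.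

Step 21
Reactants: 26 hydroxy diester
Product: 27 target CNP0179010.1
Conditions: Ac2O, pyridine, DMAP (cat.), CH2Cl2, rt
Reagents that add atoms: acetic anhydride, CC(=O)OC(C)=O
Why: DMAP-catalysed acetylation of the remaining secondary alcohol completes the triester.

**Compound list**
1 | 3-[(4-methoxybenzyl)oxy]propan-1-ol | COc1ccc(COCCCO)cc1 | starting material
2 | 2-methyl-2-vinyloxirane (isoprene monoxide, racemic) | CC1(C=C)CO1 | starting material
3 | (2R,3R)-2-ethenyl-5-[(4-methoxybenzyl)oxy]-2-methylpentane-1,3-diol (secondary OH anti to CH2OH in the zigzag through the vinyl group) | COc1ccc(COCC[C@@H](O)[C@](C)(C=C)CO)cc1 | intermediate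
4 | primary TBS ether of 3 (secondary OH free) | COc1ccc(COCC[C@@H](O)[C@](C)(C=C)CO[Si](C)(C)C(C)(C)C)cc1 | intermediate
5 | 2-{[(tert-butyldimethylsilyl)oxy]methyl}-5-[(4-methoxybenzyl)oxy]-2-methylpentane-1,3-diol (vinyl of 4 replaced by CH2OH) | COc1ccc(COCC[C@@H](O)[C@](C)(CO)CO[Si](C)(C)C(C)(C)C)cc1 | intermediate
6 | tert-butyl{[(4R,5R)-4-{2-[(4-methoxybenzyl)oxy]ethyl}-2,2,5-trimethyl-1,3-dioxan-5-yl]methoxy}dimethylsilane | COc1ccc(COCC[C@H]2OC(C)(C)OC[C@]2(C)CO[Si](C)(C)C(C)(C)C)cc1 | intermediate
7 | 2-[(4R,5R)-5-{[(tert-butyldimethylsilyl)oxy]methyl}-2,2,5-trimethyl-1,3-dioxan-4-yl]ethan-1-ol | OCC[C@H]1OC(C)(C)OC[C@]1(C)CO[Si](C)(C)C(C)(C)C | intermediate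
8 | 2-[(4R,5R)-5-{[(tert-butyldimethylsilyl)oxy]methyl}-2,2,5-trimethyl-1,3-dioxan-4-yl]acetaldehyde | O=CC[C@H]1OC(C)(C)OC[C@]1(C)CO[Si](C)(C)C(C)(C)C | intermediate
9 | 3-methylcyclopent-2-en-1-one | CC1=CC(=O)CC1 | starting material
10 | trimethyl[(4-methylcyclopenta-1,3-dien-2-yl)oxy]silane | CC1=CC(O[Si](C)(C)C)=CC1 | intermediate
11 | 5-[(1R)-1-hydroxy-2-(dioxanyl of 8)ethyl]-3-methylcyclopent-2-en-1-one, mixture of epimers at ring C5 | CC1=CC(=O)C(C1)[C@H](O)C[C@H]2OC(C)(C)OC[C@]2(C)CO[Si](C)(C)C(C)(C)C | intermediate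
12 | (5S)-5-[(1R)-1-hydroxy-2-(dioxanyl of 8)ethyl]-3,5-dimethylcyclopent-2-en-1-one | CC1=CC(=O)[C@@](C)(C1)[C@H](O)C[C@H]2OC(C)(C)OC[C@]2(C)CO[Si](C)(C)C(C)(C)C | intermediate
13 | TBS ether of 12 at the secondary (C9) hydroxyl | CC1=CC(=O)[C@@](C)(C1)[C@H](O[Si](C)(C)C(C)(C)C)C[C@H]2OC(C)(C)OC[C@]2(C)CO[Si](C)(C)C(C)(C)C | intermediate
14 | 13 with the primary silyl ether cleaved (CH2OH on dioxane C5) | CC1=CC(=O)[C@@](C)(C1)[C@H](O[Si](C)(C)C(C)(C)C)C[C@H]2OC(C)(C)OC[C@]2(C)CO | intermediate
15 | aldehyde from 14 (CHO on dioxane C5) | CC1=CC(=O)[C@@](C)(C1)[C@H](O[Si](C)(C)C(C)(C)C)C[C@H]2OC(C)(C)OC[C@]2(C)C=O | intermediate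
16 | (E)-alkenyl pinacol boronate (dioxane C5 carries (E)-CH=CH–B(pin)) | CC1=CC(=O)[C@@](C)(C1)[C@H](O[Si](C)(C)C(C)(C)C)C[C@H]2OC(C)(C)OC[C@]2(C)/C=C/B3OC(C)(C)C(C)(C)O3 | intermediate
17 | trimethylsilyl dienol ether of 16 (1-silyloxy-3,5-dimethyl-5-substituted cyclopenta-1,3-diene) | CC1=C[C@](C)(C(O[Si](C)(C)C)=C1)[C@H](O[Si](C)(C)C(C)(C)C)C[C@H]2OC(C)(C)OC[C@]2(C)/C=C/B3OC(C)(C)C(C)(C)O3 | intermediate
18 | Diels–Alder adduct: norbornene with bridgehead C1–OSiMe3, endo C11–B(pin), exo C5–C6 bond, C10 bridge (CH3 over C2=C3, C9 over C11–C5), C9–OTBS, C6/C7 acetonide | CC1=C[C@]2(O[Si](C)(C)C)[C@H](B5OC(C)(C)C(C)(C)O5)[C@@H]3[C@H]1[C@@]2(C)[C@H](O[Si](C)(C)C(C)(C)C)C[C@H]4OC(C)(C)OC[C@]34C | intermediate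
19 | diol: 18 with C1–OH and endo C11–OH | CC1=C[C@]2(O)[C@H](O)[C@@H]3[C@H]1[C@@]2(C)[C@H](O[Si](C)(C)C(C)(C)C)C[C@H]4OC(C)(C)OC[C@]34C | intermediate
20 | endo C11 methanesulfonate of 19 (C1–OH free) | CC1=C[C@]2(O)[C@H](OS(C)(=O)=O)[C@@H]3[C@H]1[C@@]2(C)[C@H](O[Si](C)(C)C(C)(C)C)C[C@H]4OC(C)(C)OC[C@]34C | intermediate
21 | diethylaluminium C1-alkoxide of 20 | CC1=C[C@]2(O[Al](CC)CC)[C@H](OS(C)(=O)=O)[C@@H]3[C@H]1[C@@]2(C)[C@H](O[Si](C)(C)C(C)(C)C)C[C@H]4OC(C)(C)OC[C@]34C | intermediate
22 | tricyclic enone (bicyclo[3.1.1]hept-3-en-2-one bridged C5 to C10 by C6–C9), C9–OTBS, C6/C7 acetonide, configuration as in the target | CC1(C)OC[C@]2(C)[C@@H]3[C@H]4C(=O)C=C(C)[C@@H]3[C@@]4(C)[C@H](O[Si](C)(C)C(C)(C)C)C[C@H]2O1 | intermediate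
23 | C9 alcohol of 22 | CC1(C)OC[C@]2(C)[C@@H]3[C@H]4C(=O)C=C(C)[C@@H]3[C@@]4(C)[C@H](O)C[C@H]2O1 | intermediate
24 | C9 3-methylbut-2-enoate of 23 | CC1(C)OC[C@]2(C)[C@@H]3[C@H]4C(=O)C=C(C)[C@@H]3[C@@]4(C)[C@H](OC(=O)C=C(C)C)C[C@H]2O1 | intermediate
25 | diol: C7–OH and C6–CH2OH, C9 senecioate | OC[C@]1(C)[C@@H]2[C@H]3C(=O)C=C(C)[C@@H]2[C@@]3(C)[C@H](OC(=O)C=C(C)C)C[C@H]1O | intermediate
26 | C6–CH2 (Z)-2-methylbut-2-enoate, C7–OH, C9 senecioate | C/C=C(/C)C(=O)OC[C@]1(C)[C@@H]2[C@H]3C(=O)C=C(C)[C@@H]2[C@@]3(C)[C@H](OC(=O)C=C(C)C)C[C@H]1O | intermediate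
27 | CNP0179010.1: C7 acetate, C9 3-methylbut-2-enoate, C6–CH2 angelate of the tricyclic enone | C/C=C(/C)C(=O)OC[C@]1(C)[C@@H]2[C@H]3C(=O)C=C(C)[C@@H]2[C@@]3(C)[C@H](OC(=O)C=C(C)C)C[C@H]1OC(C)=O | target

**Count.** Total: 21 steps. Longest linear sequence: 21 steps (1 → 27; 2, 9 and the acyl donors enter directly).

**Steps most likely to fail**

1. Step 16. The 1,2-shift may not compete: ionisation of the mesylate with capture by the C9 oxygen or elimination, cycloreversion of the 1-oxidonorbornene, or plain recovery because of the strain increase. Fallback: the shift is driven by loss of N2 instead (Tiffeneau–Demjanov-type nitrous acid deamination of a 1,2-amino alcohol). It sets out from boronate 18. Stereoretentive amination of the C–B bond (MeONH2, n-BuLi, THF, −78 → 60 °C) gives the endo C11 amine F1. K2CO3 in MeOH frees the bridgehead hydroxyl to give amino alcohol F2. NaNO2 in aqueous AcOH/THF at 0 °C forms the diazonium acetate F3, which should lose N2 with migration of C10 and give 22, where the route is rejoined.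

2. Step 13. Enolisation toward the exocyclic methyl group, or low dienophile reactivity of the alkenylboronate so that the diene decomposes before cycloaddition. Fallback: a nitroalkene dienophile and the amine route to the rearrangement. It sets out from aldehyde 15. A Henry reaction (MeNO2, Et3N) gives nitro alcohol F4, and dehydration (MsCl, Et3N) gives the (E)-nitroalkene F5. TMSOTf/Et3N forms the trimethylsilyl dienol ether F6, which should cyclise at or below room temperature with the same regiochemistry to the endo-nitro adduct F7. Zn in AcOH reduces the nitro group and removes the silyl group to give amino alcohol F2, which is diazotised as above (F3) to reach 22.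

3. Step 8. Competing γ-deprotonation of the enone, retro-aldol cleavage of the lithium aldolate before the second deprotonation, or O-alkylation. Fallback: the quaternary carbon is made in the C–C coupling itself. It sets out from 8 and 9. Ketone 9 is methylated (LDA, MeI) to 3,5-dimethylcyclopent-2-en-1-one F8 and silylated (LDA, TMSCl) to the trimethylsilyl dienol ether F9. Mukaiyama aldol addition of F9 to 8 (BF3·OEt2, CH2Cl2, −78 °C) forms C9 and C10 together; the diastereomers at C10 are separated by chromatography to reach 12.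

**Further compounds**
F1 | step 16 | endo C11 amine with bridgehead C1–OSiMe3 | CC1=C[C@]2(O[Si](C)(C)C)[C@H](N)[C@@H]3[C@H]1[C@@]2(C)[C@H](O[Si](C)(C)C(C)(C)C)C[C@H]4OC(C)(C)OC[C@]34C
F2 | step 16 | endo C11 amino C1 alcohol | CC1=C[C@]2(O)[C@H](N)[C@@H]3[C@H]1[C@@]2(C)[C@H](O[Si](C)(C)C(C)(C)C)C[C@H]4OC(C)(C)OC[C@]34C
F3 | step 16 | C11 diazonium acetate of F2 | CC1=C[C@]2(O)[C@H]([N+]#N)[C@@H]3[C@H]1[C@@]2(C)[C@H](O[Si](C)(C)C(C)(C)C)C[C@H]4OC(C)(C)OC[C@]34C.CC(=O)[O-]
F4 | step 13 | nitro alcohol from 15 (mixture at the new carbinol) | CC1=CC(=O)[C@@](C)(C1)[C@H](O[Si](C)(C)C(C)(C)C)C[C@H]2OC(C)(C)OC[C@]2(C)C(O)C[N+](=O)[O-]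
F5 | step 13 | (E)-nitroalkene | CC1=CC(=O)[C@@](C)(C1)[C@H](O[Si](C)(C)C(C)(C)C)C[C@H]2OC(C)(C)OC[C@]2(C)/C=C/[N+](=O)[O-]
F6 | step 13 | trimethylsilyl dienol ether of F5 | CC1=C[C@](C)(C(O[Si](C)(C)C)=C1)[C@H](O[Si](C)(C)C(C)(C)C)C[C@H]2OC(C)(C)OC[C@]2(C)/C=C/[N+](=O)[O-]
F7 | step 13 | endo C11 nitro adduct with C1–OSiMe3 | CC1=C[C@]2(O[Si](C)(C)C)[C@H]([N+](=O)[O-])[C@@H]3[C@H]1[C@@]2(C)[C@H](O[Si](C)(C)C(C)(C)C)C[C@H]4OC(C)(C)OC[C@]34C
F8 | step 8 | 3,5-dimethylcyclopent-2-en-1-one (racemic) | CC1=CC(=O)C(C)C1
F9 | step 8 | [(1,4-dimethylcyclopenta-1,3-dien-2-yl)oxy]trimethylsilane | CC1=CC(O[Si](C)(C)C)=C(C)C1
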